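The autumn run, charged with 0.20 M of substrate, and the midnight run, charged with 0.80 M, bracket the flask, whose 0.40 M is close to their geometric mean, so the reckoning below takes the mean of these two runs as its estimate for the flask.

| flask | substrate | gas phase | free catalyst | impurity | remark | time |
|---|---|---|---|---|---|---|
| autumn | 0.20 M | 200 mM (held) | 8 mM | 1.2 mM | run made earlier |  |
| midnight | 0.80 M | 200 mM (held) | 8 mM | 1.2 mM | run made earlier |  |
| dawn | 0.40 M | 200 mM (held) | 12 mM | 1.2 mM | run made earlier |  |
| flask | 0.40 M | 200 mM (held) | 8.0 mM | 1.2 mM |  | 2.5 min |

| run | time / s | product / % |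
|---|---|---|
| autumn | 12.0 | 3.0 |
| autumn | 25.0 | 6.2 |
| autumn | 40.0 | 10.7 |
| autumn | 50.0 | 11.9 |
| autumn | 60.0 | 15.2 |
| autumn | 80.0 | 18.8 |
| autumn | 90.0 | 20.4 |
| midnight | 12.0 | 1.5 |
| midnight | 25.0 | 5.2 |
| midnight | 40.0 | 8.3 |
| midnight | 50.0 | 9.4 |
| midnight | 60.0 | 11.6 |
| midnight | 80.0 | 15.4 |
| midnight | 90.0 | 16.0 |
| dawn | 10.0 | 2.0 |
| dawn | 25.0 | 7.8 |
| dawn | 40.0 | 12.2 |
| dawn | 60.0 | 17.2 |
| dawn | 90.0 | 22.8 |

(readings scatter by 0.5 percentage points)

- the analysis behind the earlier runs scatters by 0.5 percentage points, standard deviation
- at the start none of the gas phase is in solution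

- ochre: doubling the amount of free catalyst, all else as stated
- green: doubling the saturation concentration of gas phase, all else as stated
- violet: doubling the transfer coefficient of the gas phase, all else as stated

* amount of product at 2.5 min, in percent of the substrate charged
* the change that raises the amount of product at 2.5 min, in percent of the substrate charged most ("none" if none brings more than 2 percentage points) (ochre / green / violet / none)
* amount of product at 2.5 min, in percent of the substrate charged, after violet

The useful count is L, the logarithm of substrate charged over substrate left, taking the substrate left as the charge less the product, and its slope r is the pseudo-first-order rate constant of the substrate. Averaged over the autumn and midnight runs, L stands at 0.0228 after 12.0 s, 0.0999 after 40.0 s and 0.201 after 90.0 s. So r reads 0.00275 s⁻¹ around 26.0 s but sags to a reading of 0.00203 s⁻¹ around 65.0 s.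

This reckoning assumes the sag of a catalyst lost in pairs, where r falls inversely as τ + t. The sag time τ, the time in which r falls to half of its start, then reads 82.7 s, a reading that carries the scatter of the early points. L then gains G = r(τ + t) = 0.299 per factor e in τ + t. The stretch beyond the last reading is then reckoned as a correction to the averaged L: from 90.0 s to 2.5 min, L reaches 0.291, which gives an estimate of 25.2% product for the flask.

The forecast gives 28.5%, higher than this reckoning, names green as the best change and puts violet at 30.5%, on the ground that “Violet only removes the small transfer resistance”.

The simulation gives 26.8%, with green best at a gain of 20 percentage points, violet at a gain of 15 points and ochre at a gain of 7.1 points; after violet the flask holds 42.2%, above the forecast's value for violet.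

    gas phase ⇌ dissolved gas, rate k1*(csat - [dissolved gas]) (kL = 0.0224 s⁻¹)
    substrate + dissolved gas + free catalyst → free catalyst + product (k = 20.1 M⁻² s⁻¹)
    free catalyst + impurity → spent catalyst A (k = 841 M⁻¹ s⁻¹)
    dissolved gas → decomposed reagent (k = 0.0882 s⁻¹)
    2 free catalyst → spent catalyst B (k = 1.19 M⁻¹ s⁻¹)

At 2.5 min the flask is not at rest: 73% of the substrate remains, and 24.8% of the catalyst charge is still free. Carried from the simulated 26.8% with the same τ and G, the reckoning gives 46.9% for the neighbour flask at 10 min, which stores 49.4%, and 58.7% at 25.0 min, where the flask stores 62.1%. Ten times the time still moves the substrate in the flask to 37.9% of its charge, free catalyst to 3.36% of its charge, and decomposed reagent from 0.421 M to 5.13 M.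

The data come from a simulation for substances that don't exist; noise was put on by code.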